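**Retrosynthetic overview** (farnesane numbering: C1 = OCH2, C3 = chain carbinol, C6 = ring CH, C7 = ring carbinol, C10 = ring C=O, C11 = CMe2)
1. C1–OAr by Mitsunobu coupling with umbelliferone; C1/C2 from an allyl group (ozonolysis, reduction); C3 by catalytic asymmetric allylboration of a methyl ketone; C3/C4 by olefination and hydrogenation at a C5 aldehyde.
2. Feature that carries the plan: in ring C6–C11 the CMe2 carbon C11 lies between C6 (CH bearing exocyclic C5) and C10 (C=O). This is the CMe2-containing six-membered ring of a bicyclo[3.1.1]heptan-6-one whose carbonyl bridge, bonded to C6 and C10, is C5.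
3. Key disconnection: epoxy γ-lactone 4 from epoxy cyclobutanone 3 by Baeyer–Villiger oxygen insertion into the C5–C10 bond; LiAlH4 then opens the lactone (C5–OH, C10–OH) and the epoxide (C7–OH, C8H2).
4. 3 from chrysanthenone 2 by epoxidation anti to the CMe2 bridge; 2 from (1R,5R)-(+)-verbenone 1 by a photochemical 1,3-shift, which fixes C6.
5. Ring order: carbocycle from the chiral pool (step 1), oxirane (step 2), lactone ring made in step 3 and opened together with the oxirane in step 4; the coumarin is bought.

Key step: step 3

Assumption 1: the diol catalyst of step 8 is assumed to distinguish methyl from the larger ketone substituent in the same sense for aryl and primary-alkyl methyl ketones. The enantiomer of 3,3'-dibromo-1,1'-bi-2-naphthol used is therefore the one that converts acetophenone into (S)-2-phenylpent-4-en-2-ol (Si-face attack).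
Assumption 2: (+)-verbenone of high optical purity is bought; it is also accessible by allylic oxidation of (+)-α-pinene.

**Step 1**
Reactants: 1 (1R,5R)-(+)-verbenone
Product: 2 (1S,5R)-2,7,7-trimethylbicyclo[3.1.1]hept-2-en-6-one (chrysanthenone)
Conditions: hν (Hg lamp, Pyrex, λ > 300 nm), cyclohexane, rt, stopped at partial conversion
Reagents that add atoms: none
Why: Photochemical 1,3-alkyl shift of the enone (verbenone–chrysanthenone photoisomerisation): the CMe2 carbon moves from C5 to C3 of 1 while staying bonded to C1, so the new bridgehead (future C6) is fixed by the bicyclic frame relative to the untouched C1, and short irradiation limits secondary photolysis of 2.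

**Step 2**
Reactants: 2 (1S,5R)-chrysanthenone
Product: 3 (1R,2R,3S,5R)-2,3-epoxy-2,7,7-trimethylbicyclo[3.1.1]heptan-6-one (epoxide oxygen syn to the C=O bridge)
Conditions: DMDO, acetone, 0 °C
Reagents that add atoms: dimethyldioxirane, CC1(C)OO1
Why: Electrophilic epoxidation by a dioxirane under neutral conditions, which cannot trigger a Baeyer–Villiger oxidation while the cyclobutanone is still allylic; the syn methyl of the CMe2 bridge blocks one alkene face, so oxygen should be delivered from the carbonyl-bridge face, setting C7 and C8 with C7–O cis to the C5 bridge.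

**Step 3**
Reactants: 3 (1R,2R,3S,5R)-2,3-epoxy-2,7,7-trimethylbicyclo[3.1.1]heptan-6-one
Product: 4 (1R,2R,3S,5R)-2,3-epoxy-2,8,8-trimethyl-6-oxabicyclo[3.2.1]octan-7-one
Conditions: mCPBA, NaHCO3, CH2Cl2, 0 °C → rt
Reagents that add atoms: 3-chloroperoxybenzoic acid (mCPBA), OOC(=O)c1cccc(Cl)c1
Why: The peracid adds to the strained cyclobutanone carbonyl (the future C5) to give a Criegee adduct, and a 1,2-shift of the bridgehead C10 from carbon to oxygen with loss of 3-chlorobenzoate places the new oxygen between C5 and C10; release of four-ring strain makes this far faster than with an unstrained ketone. The closest known reaction type is the Baeyer–Villiger ring expansion of fused and bridged cyclobutanones to γ-lactones. The one ring formed, the five-membered lactone O–C5–C6–C11–C10, arises by this one-atom ring expansion (a migration, not a cyclisation), and the carbocycle C6–C11 is left intact. No stereocentre is created: C10 migrates with retention, and C6, C7 and C8 are spectators. The selectivity needed is migration of C10 in preference to C6; both are secondary bridgeheads, but C6 is bonded to the fully substituted, oxygen-bearing epoxide carbon C7, which makes it electron-poorer and more encumbered, whereas C10 carries only the C9 methylene, and because the C5 bridge is syn to the epoxide oxygen the adduct has no anti-periplanar path for a fragmentation that would open the epoxide. The bicarbonate buffer keeps the acid-labile epoxide closed.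

**Step 4**
Reactants: 4 (1R,2R,3S,5R)-2,3-epoxy-2,8,8-trimethyl-6-oxabicyclo[3.2.1]octan-7-one
Product: 6 (1S,2S,4R)-2-(hydroxymethyl)-1,3,3-trimethylcyclohexane-1,4-diol, via epoxy diol 5 (not isolated)
Conditions: LiAlH4 (excess), THF, 0 °C → reflux; aqueous NaOH work-up
Reagents that add atoms: none
Why: Hydride reduction of the lactone to the C5/C10 diol followed by SN2 opening of the trisubstituted epoxide at the less substituted C8, anti to the epoxide oxygen (trans-diaxial opening), so the C7–O bond and the C7 configuration from step 2 are kept; both alkoxides sit on the epoxide-oxygen face and cannot open the epoxide themselves.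

**Step 5**
Reactants: 6 (1S,2S,4R)-2-(hydroxymethyl)-1,3,3-trimethylcyclohexane-1,4-diol
Product: 7 (1R,2S)-2-hydroxy-2,6,6-trimethyl-5-oxocyclohexane-1-carbaldehyde
Conditions: (COCl)2, DMSO, CH2Cl2, −78 °C; Et3N, −78 → 0 °C
Reagents that add atoms: none
Why: Swern oxidation: the primary and the secondary hydroxyl are both turned into alkoxysulfonium ions before the base is added, so no lactol that could be oxidised on to a lactone is passed, the tertiary C7 hydroxyl cannot be oxidised, and the low temperature and weak base should spare the β-hydroxy aldehyde from retro-aldol cleavage and C6 epimerisation.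

**Step 6**
Reactants: 7 (1R,2S)-2-hydroxy-2,6,6-trimethyl-5-oxocyclohexane-1-carbaldehyde; 8 dimethyl (2-oxopropyl)phosphonate
Product: 9 (3E)-4-[(1R,2S)-2-hydroxy-2,6,6-trimethyl-5-oxocyclohexyl]but-3-en-2-one
Conditions: LiCl, iPr2NEt, MeCN, rt
Reagents that add atoms: none
Why: Horner–Wadsworth–Emmons olefination with the lithium-chelated β-keto phosphonate anion formed by a weak amine base, which adds to the aldehyde but not to the hindered α,α-dimethyl ketone, should give the E enone and is mild enough for the β-hydroxy aldehyde.

**Step 7**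
Reactants: 9 (3E)-4-[(1R,2S)-2-hydroxy-2,6,6-trimethyl-5-oxocyclohexyl]but-3-en-2-one
Product: 10 (3R,4S)-4-hydroxy-2,2,4-trimethyl-3-(3-oxobutyl)cyclohexan-1-one
Conditions: H2 (1 atm), Pd/C, EtOAc, rt
Reagents that add atoms: none
Why: Heterogeneous catalytic hydrogenation of the conjugated alkene; the ketones and the tertiary alcohol are inert under these conditions and no stereocentre is touched.

**Step 8**
Reactants: 10 (3R,4S)-4-hydroxy-2,2,4-trimethyl-3-(3-oxobutyl)cyclohexan-1-one
Product: 11 (3R,4S)-4-hydroxy-3-[(3R)-3-hydroxy-3-methylhex-5-en-1-yl]-2,2,4-trimethylcyclohexan-1-one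
Conditions: allyl-B(OiPr)2, 3,3'-dibromo-1,1'-bi-2-naphthol (15 mol %, enantiomer as in assumption 1), PhMe/PhCF3 3:1, −35 °C; aqueous work-up
Reagents that add atoms: allyldiisopropoxyborane, C=CCB(OC(C)C)OC(C)C
Why: Chiral-diol-catalysed asymmetric allylboration of a ketone: exchange of an isopropoxy group for the binaphthol gives a chiral allylboronate that transfers allyl through a closed chair transition state to the Si face of the C3 methyl ketone (methyl against the C4 chain), which should set C3 as R under catalyst control, while the α-quaternary C10 ketone is too hindered to react.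

**Step 9**
Reactants: 11 (3R,4S)-4-hydroxy-3-[(3R)-3-hydroxy-3-methylhex-5-en-1-yl]-2,2,4-trimethylcyclohexan-1-one
Product: 14 (3R,4S)-3-[(3R)-3,5-dihydroxy-3-methylpentyl]-4-hydroxy-2,2,4-trimethylcyclohexan-1-one, via ozonide 12 (not isolated), via hydroxy aldehyde 13 (not isolated)
Conditions: O3, CH2Cl2, −78 °C; PPh3, −78 °C → rt; NaBH(OAc)3, AcOH (cat.), rt
Reagents that add atoms: ozone, [O-][O+]=O
Why: Ozonolysis of the only alkene, phosphine reduction of the ozonide to the β-hydroxy aldehyde and chemoselective reduction with the mild NaBH(OAc)3, which is assisted by the C3 hydroxyl and should reduce the aldehyde but not the hindered C10 ketone; C3 is not affected.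

**Step 10**
Reactants: 14 (3R,4S)-3-[(3R)-3,5-dihydroxy-3-methylpentyl]-4-hydroxy-2,2,4-trimethylcyclohexan-1-one; 15 umbelliferone (7-hydroxy-2H-chromen-2-one)
Product: 16 7-{[(3R)-3-hydroxy-5-[(1R,2S)-2-hydroxy-2,6,6-trimethyl-5-oxocyclohexyl]-3-methylpentyl]oxy}-2H-chromen-2-one (target)
Conditions: PPh3, DIAD, THF, 0 °C → rt
Reagents that add atoms: none
Why: Mitsunobu etherification: the primary C1 hydroxyl is activated as the alkoxyphosphonium ion and displaced by the acidic 7-hydroxyl of the coumarin, whereas the two tertiary alcohols are too hindered to be activated; no stereocentre is involved.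

**Compound list**
1 | (1R,5R)-(+)-verbenone | CC1(C)[C@@H]2C(=O)C=C(C)[C@H]1C2 | starting material
2 | (1S,5R)-2,7,7-trimethylbicyclo[3.1.1]hept-2-en-6-one (chrysanthenone) | CC1(C)[C@H]2CC=C(C)[C@@H]1C2=O | intermediate
3 | (1R,2R,3S,5R)-2,3-epoxy-2,7,7-trimethylbicyclo[3.1.1]heptan-6-one | CC1(C)[C@H]2C[C@@H]3O[C@]3(C)[C@@H]1C2=O | intermediate
4 | (1R,2R,3S,5R)-2,3-epoxy-2,8,8-trimethyl-6-oxabicyclo[3.2.1]octan-7-one | CC1(C)[C@H]2C[C@@H]3O[C@]3(C)[C@@H]1C(=O)O2 | intermediate
5 | epoxy diol: 2-(hydroxymethyl)-1,3,3-trimethyl-7-oxabicyclo[4.1.0]heptan-4-ol (lactone of 4 reduced, epoxide intact, all oxygens on one ring face) | CC1(C)[C@H](O)C[C@@H]2O[C@]2(C)[C@@H]1CO | intermediate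
6 | (1S,2S,4R)-2-(hydroxymethyl)-1,3,3-trimethylcyclohexane-1,4-diol | CC1(C)[C@H](O)CC[C@](C)(O)[C@@H]1CO | intermediate
7 | (1R,2S)-2-hydroxy-2,6,6-trimethyl-5-oxocyclohexane-1-carbaldehyde | CC1(C)C(=O)CC[C@](C)(O)[C@@H]1C=O | intermediate
8 | dimethyl (2-oxopropyl)phosphonate | COP(=O)(CC(C)=O)OC | starting material
9 | (3E)-4-[(1R,2S)-2-hydroxy-2,6,6-trimethyl-5-oxocyclohexyl]but-3-en-2-one | CC1(C)C(=O)CC[C@](C)(O)[C@@H]1/C=C/C(C)=O | intermediate
10 | (3R,4S)-4-hydroxy-2,2,4-trimethyl-3-(3-oxobutyl)cyclohexan-1-one | CC1(C)C(=O)CC[C@](C)(O)[C@@H]1CCC(C)=O | intermediate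
11 | (3R,4S)-4-hydroxy-3-[(3R)-3-hydroxy-3-methylhex-5-en-1-yl]-2,2,4-trimethylcyclohexan-1-one | CC1(C)C(=O)CC[C@](C)(O)[C@@H]1CC[C@@](C)(O)CC=C | intermediate
12 | (3R,4S)-4-hydroxy-3-[(3R)-3-hydroxy-3-methyl-4-(1,2,4-trioxolan-3-yl)butyl]-2,2,4-trimethylcyclohexan-1-one (ozonide, both epimers at the trioxolane carbon) | CC1(C)C(=O)CC[C@](C)(O)[C@@H]1CC[C@@](C)(O)CC2OCOO2 | intermediate
13 | (3R)-3-hydroxy-5-[(1R,2S)-2-hydroxy-2,6,6-trimethyl-5-oxocyclohexyl]-3-methylpentanal | CC1(C)C(=O)CC[C@](C)(O)[C@@H]1CC[C@@](C)(O)CC=O | intermediate
14 | (3R,4S)-3-[(3R)-3,5-dihydroxy-3-methylpentyl]-4-hydroxy-2,2,4-trimethylcyclohexan-1-one | CC1(C)C(=O)CC[C@](C)(O)[C@@H]1CC[C@@](C)(O)CCO | intermediate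
15 | umbelliferone (7-hydroxy-2H-chromen-2-one) | Oc1ccc2ccc(=O)oc2c1 | starting material
16 | 7-{[(3R)-3-hydroxy-5-[(1R,2S)-2-hydroxy-2,6,6-trimethyl-5-oxocyclohexyl]-3-methylpentyl]oxy}-2H-chromen-2-one | CC1(C)C(=O)CC[C@](C)(O)[C@@H]1CC[C@@](C)(O)CCOc1ccc2ccc(=O)oc2c1 | target

**Totals**
Total step count: 10. Longest linear sequence: 10 steps (1 to 16); 8 and 15 are bought.

**Steps most likely to fail**

Step 3. The Criegee adduct may collapse with migration of C6 instead of C10, or with both, because the two bridgeheads differ only in their β-substituents; the preference for C10 is a prediction. The fallback moves regiocontrol from the substrate to a catalyst. It sets out from 3, which is oxidised with O2 by a Baeyer–Villiger monooxygenase (whole cells with cofactor recycling, buffer near pH 7.5). This is a known way to convert fused and bridged cyclobutanones into either lactone regioisomer, depending on the enzyme. A panel of enzymes is screened for the C10-migration lactone, which is 4, and the route is rejoined at 4. The neutral medium also spares the epoxide, and an enantioselective enzyme would at the same time reject the minor enantiomer. This fallback makes no new compound (F0).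

Step 8. The catalyst may discriminate poorly between the methyl group and the unbranched C4 chain, and an uncatalysed allyl transfer from a boronate formed at the C7 hydroxyl may add to the problem; either would give a mixture of C3 epimers. The fallback moves the allylation to the enone stage, where the alkenyl/methyl contrast is much larger. It sets out from 9, which under the same diol-catalysed allylboration should give dienol F1 (same spatial arrangement at C3; the descriptor reads S only because the alkenyl branch outranks allyl). The terminal alkene, the only unhindered one, is cleaved (OsO4 cat., NaIO4, 2,6-lutidine, dioxane/H2O) to unsaturated hydroxy aldehyde F2. NaBH(OAc)3 reduces this to unsaturated diol F3. Hydrogenation (H2, Pd/C, EtOAc) saturates the C4–C5 alkene and rejoins the route at 14.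

Step 1. Secondary photolysis of 2 (α-cleavage to an achiral dienyl ketene that recloses thermally) erodes the optical purity carried over from 1; the ee of 2 is to be assayed by chiral GC. The fallback adds a resolution at the first polyol. It sets out from 6: selective acylation of the primary hydroxyl with (S)-2-methoxy-2-phenylacetic acid (DCC, DMAP, CH2Cl2) gives mandelate ester F4 together with diastereomeric ester F5 from the minor enantiomer. F5 is removed by crystallisation or chromatography, and LiOH in THF/H2O cleaves F4 back to 6 of full optical purity, where the route is rejoined.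

**Further compounds**
F0 | step 3 | none | none
F1 | step 8 | (3R,4S)-4-hydroxy-3-[(1E,3S)-3-hydroxy-3-methylhexa-1,5-dien-1-yl]-2,2,4-trimethylcyclohexan-1-one | CC1(C)C(=O)CC[C@](C)(O)[C@@H]1/C=C/[C@@](C)(O)CC=C
F2 | step 8 | (3S,4E)-3-hydroxy-5-[(1R,2S)-2-hydroxy-2,6,6-trimethyl-5-oxocyclohexyl]-3-methylpent-4-enal | CC1(C)C(=O)CC[C@](C)(O)[C@@H]1/C=C/[C@@](C)(O)CC=O
F3 | step 8 | (3R,4S)-3-[(1E,3S)-3,5-dihydroxy-3-methylpent-1-en-1-yl]-4-hydroxy-2,2,4-trimethylcyclohexan-1-one | CC1(C)C(=O)CC[C@](C)(O)[C@@H]1/C=C/[C@@](C)(O)CCO
F4 | step 1 | [(1S,2S,5R)-2,5-dihydroxy-2,6,6-trimethylcyclohexyl]methyl (2S)-2-methoxy-2-phenylacetate | CC1(C)[C@H](O)CC[C@](C)(O)[C@@H]1COC(=O)[C@@H](OC)c1ccccc1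
F5 | step 1 | [(1R,2R,5S)-2,5-dihydroxy-2,6,6-trimethylcyclohexyl]methyl (2S)-2-methoxy-2-phenylacetate | CC1(C)[C@@H](O)CC[C@@](C)(O)[C@H]1COC(=O)[C@@H](OC)c1ccccc1
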